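Readings and results were generated by integration for an exercise; noise was put on by code.

If a protic impurity competes for the starting material, the first question is whether it leaves the second-catalyst cycle short of supply, so I set two amounts against each other.

| setting | dawn | winter | oak | cedar | birch | elm |
|---|---|---|---|---|---|---|
| starting material | 0.10 M | 0.10 M | 0.10 M | 0.10 M | 0.10 M | 0.10 M |
| partner | 1.3 equiv | 2 equiv | 2.00 equiv | 2.00 equiv | 2.00 equiv | 2.00 equiv |
| protic impurity | 0.010 M | 0.010 M | 0.0100 M | 0.0200 M | 0.0400 M | 0.0800 M |
| free catalyst | 6.1 mol% | 6.1 mol% | 6.1 mol% | 6.1 mol% | 6.1 mol% | 6.1 mol% |
| precatalyst | 0.2 mol% | 0.4 mol% | 0.2 mol% | 0.2 mol% | 0.2 mol% | 0.2 mol% |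
| remark | run made earlier | run made earlier |  |  |  |  |
| time |  |  | 3.0 h | 3.0 h | 3.0 h | 3.0 h |

- dawn (time / min: target / %): 8.00: 0; 15.0: 1.0; 30.0: 1.3; 60.0: 5.1; 120: 7.4
- winter (time / min: target / %): 20.0: 0; 40.0: 4.4; 60.0: 6.5; 80.0: 9.7; 120: 13.9

(each reading ± 1 percentage point)

- the numbers in the tables scatter by 1 percentage point (one standard deviation)
- reactions considered so far: starting material + free catalyst -> free catalyst + open intermediate; second catalyst + open intermediate <-> catalyst intermediate; partner + catalyst intermediate -> second catalyst + target; 2 free catalyst <-> resting dimer; starting material + protic impurity -> quenched substrate; partner + precatalyst -> second catalyst + spent reagent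
- no earlier run changes the charge of protic impurity; that part of a forecast is a guess
- "hardly changes" means that all values lie within two and a half points (for a concentration: within two and a half percent of the largest)

- amount of target at the end, in percent of the starting material charged for oak, cedar, birch, elm, in this order
- the shape of the row from first to last (rises, then falls / hardly changes / falls, then rises / falls all the way / rises all the way)

The first amount came from the dawn readings. I took the slope s of the target between the second and last readings, as a fraction of the charge:

s = 0.0366 h⁻¹

Winter, with twice the precatalyst of dawn and more partner, gave 0.0712 h⁻¹, twice the dawn slope. The two runs differ in two settings, so this was no clean test, but I treated the second-catalyst cycle as the rate-limiting step. Oak, cedar, birch and elm all carry the dawn loading of precatalyst, so I defined the cycle output D as the target that this slope delivers over the time given: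

D = s × 3.0 h = 11.0%

This is a reading and carries the scatter of its points.

The second amount was the worst-case supply S for elm, the flask with the most impurity. I supposed that each impurity molecule removed one molecule of starting material, and took what remained as a share of the charge:

S = 20.0%

S stood above D, by a factor of 1.82. I therefore expected about D in each flask and a flat row, although no earlier run had varied the impurity, so this was a guess.

The forecast gave 11%, 11%, 10.8% and 10.2%, with the shape hardly changes, and argued that “The rate depends on the catalyst, so the row should stay nearly flat”.

The flasks gave 10.7%, 10.4%, 9.86% and 8.89%: the row hardly changes.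

    starting material + free catalyst → free catalyst + open intermediate (k = 25.8 L mol⁻¹ min⁻¹)
    second catalyst + open intermediate ⇌ catalyst intermediate (K = 19.4 L mol⁻¹, k = 4.21 L mol⁻¹ min⁻¹)
    partner + catalyst intermediate → second catalyst + target (k = 16.1 L mol⁻¹ min⁻¹)
    2 free catalyst ⇌ resting dimer, settled at all times (K = 191 L mol⁻¹)
    starting material + protic impurity → quenched substrate (k = 0.314 L mol⁻¹ min⁻¹)
    partner + precatalyst → second catalyst + spent reagent (k = 1.19 L mol⁻¹ min⁻¹)

Oak ended at 10.7%, beside the D of 11.0% read from dawn. In elm, the quench took 22.3% of the starting material, yet 68.8% still stood as open intermediate at 3.00 h, which is 6.25 times D, while the target lay at 8.89%. Elm was short mainly of time, because the time given was the main thing holding the target back: the same flask reached 56.8% at 30.0 h.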